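## Structural features

The target 11 is 5,7-dihydroxy-6-methyl-2-nonacosyl-4H-chromen-4-one (C39H66O4). It is a γ-pyrone ring (O1, C2, C3, C4, C4a, C8a) fused through C4a–C8a to a benzenoid ring (C4a, C5, C6, C7, C8, C8a), with an unbranched C29 chain on C2. It has no stereocentre and no stereogenic double bond, so every selectivity question is constitutional. The benzenoid ring is a C-methylphloroglucinol: oxygen on C5, C7 and C8a, CH3 on C6, H only on C8, and the 5-OH hydrogen-bonded to the C4 carbonyl. The real difficulty is to place CH3 on C6 and not on C8. An acylated methylphloroglucinol has two different ortho oxygens, either can become O1, and ring opening at C2 under strong acid or base lets the two chromones interconvert (Wessely–Moser type). Fragile points are C2 (a Michael acceptor, attacked by hydroxide or alkoxide on heating), the oxidisable electron-rich arene, and the two acidic phenols, which normally force a protection/deprotection cycle. A second, practical difficulty is that the C29 chain makes every intermediate a wax with poor solubility in the cold, and few long-chain building blocks (C28 and C30 alcohols and acids) can be bought. The key step exploits the unbroken polyketide alternation of the skeleton: C8–C7–C6(CH3)–C5 is a 2-methylacetoacetate unit (γ-carbon, ketone carbon, methyl-bearing α-carbon, ester carbon), C8a is the vinylogous acyl carbon of the γ-pyrone ring, and C4a is its nucleophilic α-carbon. The benzenoid ring can therefore be grown onto a finished γ-pyrone through the bonds C8–C8a and C4a–C5, and the methyl group is then locked between C5 and C7 by the constitution of the four-carbon partner.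

## Logic of the disconnections

In one sentence: 11 is made by a one-flask anionic formal [4+2] benzannulation of the four-carbon dianion 9 onto the γ-pyrone 7. The arene is built on the heterocycle, whereas the route drawn first builds the heterocycle on a ready-made arene.

**11 ⇒ 10, bond C4a–C5.**
- Reason: this bond joins the nucleophilic α-carbon of the pyrone ring to a carbon at the carboxyl level.
- Gain: cutting it opens the benzenoid ring and turns both phenols back into carbonyl groups, so no phenol ever needs protection. A hexasubstituted bicyclic arene becomes a monocyclic pyrone with a linear side chain.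
- Demand: the charge of 10 must sit on the CH2 next to the ring and not on the methyl-bearing carbon, and the extended enolate must react at its ring carbon. Aromatisation pays for the closure.

**10 ⇒ 7 + 9 (9 from 8 by double deprotonation), bond C8–C8a.**
- Reason: C8a is acyl-like. A leaving group there marks the one site where the ring is to grow, and the terminal carbanion of 9 is its natural partner.
- Gain: full convergence. Four benzenoid carbons, the methyl group and both phenolic oxygens come from one bulk chemical, and the choice between a 6-methyl and an 8-methyl product disappears.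
- Demand: addition at C2 of 7 must be faster than proton abstraction from C1′ of its chain and than attack at C4 or C6.

**7 ⇒ 5 (through 6), bond O–CH3 on the oxygen of the future C8a.**
- Reason: 7 is the less stable O-methyl isomer of a tautomeric pair and can only come from methyl transfer to the lactone carbonyl oxygen of neutral 5.
- Gain: 5 is a simple homologue of the bulk chemical 3.
- Demand: no base may be present until methyl transfer is complete, otherwise O4 is methylated.

**5 ⇒ 4 + 2 (4 from 3), bond C1′–C2′ of the chain.**
- Reason: it is the sp3–sp3 bond next to an acidifying ring, and the split 1 + 28 matches a commercial chain length.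
- Gain: the whole chain comes from one purchased alcohol and the ring from a bulk lactone.
- Demand: C-alkylation at the exocyclic carbon of the dianion, and a temperature window in which 2 stays in solution and 4 survives.

**2 ⇒ 1, C–I for C–O.** This is a functional group interchange that gives the best leaving group for a slow SN2 reaction. The forward step only has to run warm enough to keep the wax dissolved.

## Other disconnections considered

**Alternative 1:** cut O1–C2 and C2–C3 (the first that comes to mind).
- Forward key step: acylation of the enolate of 1-(2,4,6-trihydroxy-3-methylphenyl)ethanone A1, or the Baker–Venkataraman rearrangement of its ester, with triacontanoyl chloride A2. This gives the diketone A3, which is then cyclodehydrated with acid.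
- A3 has two non-equivalent ortho hydroxyls, so closure can give 11 or its 8-methyl isomer A4, and ring opening lets the two equilibrate.
- Differentiated protection does not help by itself. The less hindered ortho OH, next to H, is the one that must become O1, but it is also the one that is capped first. The natural order of reactivity therefore leads to A4.
- Three phenols to mask and unmask add several steps, and the core problem is moved rather than solved. The chosen plan has no such choice and no protecting group.

**Alternative 2:** cut C2–C1′ as a radical union.
- Forward key step: decarboxylative Giese addition of the primary C29 radical released from the redox-active ester A5 (photoredox or cathodic reduction) to C2 of 5,7-dihydroxy-6-methylchromone A6. This gives the racemic chromanone A7, which is then dehydrogenated.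
- The polarity match is good (nucleophilic radical, electrophilic C2).
- However, A6 is not a commercial compound and carries exactly the 6-/8-methyl problem, so the hardest part is left to a conventional synthesis.
- The addition also overshoots to the chromanone level, creates a stereocentre only to destroy it, and the re-oxidation has to spare a free phloroglucinol ring. The phenolic O–H bonds are hydrogen-atom donors toward the alkyl radical, which again calls for protection.

**Alternative 3:** cut C7–C8 and C4a–C5, a [3+3] with the pyrone as 1,3-dinucleophile.
- Forward key step: 2,6-dimethyl-4H-pyran-4-one A8 is alkylated once with 2 to give 2-methyl-6-nonacosyl-4H-pyran-4-one A9. A9 is then doubly acylated, at the lateral CH3 and then at ring C3, by methylmalonyl dichloride A10.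
- The symmetric three-carbon piece also locks the methyl group, and on paper the plan is one step shorter. The key step is hard to defend, for three reasons.
  - A9 has two lateral sites of similar acidity and nothing marks the right one, so growth from C1′ of the chain would give the isomer A11.
  - A10 has an acidic C–H that quenches the lateral anion and collapses to a chlorocarbonyl ketene prone to oligomerisation.
  - The mono-acylated stage is far more acidic than A9, so proton transfer stops conversion.
- In the chosen plan the polarity is reversed, and a leaving group defines the site.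

Key step: step 4

Remark on the chemistry: the SMILES holds no stereocentre and no stereogenic double bond, so the target is achiral and the demand for a single enantiomer is met by constitution alone; the side chain is read as unbranched nonacosyl (29 carbons, C39H66O4). LDA is taken as a commercial solution.

## Route

Step 1
Reactants: 1 1-octacosanol
Product: 2 1-iodooctacosane
Conditions: I2, PPh3, imidazole, toluene, 80 °C
Reagents that add atoms: iodine, II
Why: Appel-type iodination: the alkoxyphosphonium ion of a primary alcohol is displaced by iodide in a clean SN2 reaction, and warm toluene keeps the wax in solution. No other functional group is present.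

Step 2
Reactants: 2 1-iodooctacosane; 3 4-hydroxy-6-methyl-2H-pyran-2-one (triacetic acid lactone)
Product: 5 4-hydroxy-6-nonacosyl-2H-pyran-2-one, via dilithio dianion of triacetic lactone 4 (not isolated)
Conditions: 3 (1.5 equiv), LDA (3.1 equiv), THF–DMPU, −78 → 0 °C; 2 in warm THF, 0 → 40 °C; 1 M HCl
Reagents that add atoms: none
Why: Dianion alkylation: the last-formed, most basic site (the exocyclic CH2 carbanion) is the most nucleophilic, so the SN2 reaction with the primary iodide should take place there and not at O4 or C3. The excess of 4 suppresses a second alkylation, and 1 + 28 carbons give the C29 chain.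

Step 3
Reactants: 5 4-hydroxy-6-nonacosyl-2H-pyran-2-one
Product: 7 2-methoxy-6-nonacosyl-4H-pyran-4-one, via 4-hydroxy-2-methoxy-6-nonacosylpyrylium triflate 6 (not isolated)
Conditions: MeOTf (1.3 equiv), CH2Cl2, rt → 40 °C; then sat. aq. NaHCO3
Reagents that add atoms: methyl trifluoromethanesulfonate, COS(=O)(=O)C(F)(F)F
Why: Regiospecific methylation of a neutral protomeric ambident system: with no base present the only free basic site of 5 is the lactone carbonyl oxygen, whose methylation gives the stabilised pyrylium ion 6. Loss of the 4-OH proton on work-up then gives the α-methoxy-γ-pyrone, the known way to this isomer.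

Step 4
Reactants: 7 2-methoxy-6-nonacosyl-4H-pyran-4-one; 8 methyl 2-methyl-3-oxobutanoate (methyl 2-methylacetoacetate)
Product: 11 5,7-dihydroxy-6-methyl-2-nonacosyl-4H-chromen-4-one, via dilithio dianion of methyl 2-methylacetoacetate 9 (not isolated), via lithium enolate of the pyranyl keto ester 10 (not isolated)
Conditions: 8 (3 equiv), LDA (6 equiv), THF, 0 °C; 7 in warm THF added slowly, 0 °C → rt; MeOH (discharges excess 9), 50 °C; 1 M HCl, 0 °C
Reagents that add atoms: none
Why: Proposed new method: the γ-carbanion of 9 should add to C2 of 7, which carries the ring oxygen and OMe and is thus a vinylogous carbonate carbon, and expel methoxide (addition–elimination, SNV), which re-forms the γ-pyrone as the enolate 10 and makes C8–C8a. Once the excess of 9 is discharged with MeOH, proton exchange moves the charge of 10 to the CH2 between pyrone and ketone, so that the ester is no longer part of an enolate and an extended dienolate results whose α-terminus is pyrone C3 (future C4a), the site at which such dienolates react kinetically. C3 attacks the ester carbonyl in a 6-(enolexo)-exo-trig Claisen (Dieckmann-type) closure that makes C4a–C5 and closes the only new ring, the carbocycle; methoxide leaves and the dione tautomerises to the 5,7-bis-phenoxide, an irreversible aromatisation that drives the sequence. The closest known reaction types are the Staunton–Weinreb annulation (ester-bearing carbanion plus pyrone, conjugate addition then Claisen closure), the displacement of the α-methoxy group of γ-pyrones by stabilised carbanions, and the Claisen-type cyclisation of 3,5,7-trioxo esters to acylphloroglucinols; new is a β-keto ester dianion as the four-carbon partner, which delivers a free phloroglucinol-type ring. Site selectivity (C2 over C6 and C4=O) rests on the leaving group, because only the adduct at C2 can collapse irreversibly while adducts of this stabilised nucleophile at the other sites can revert. Closure selectivity rests on ring size: the other nucleophilic sites of the anion (lateral carbon, ketone oxygen, pyrone oxygen) would give four- or eight-membered rings, and pyrone C5 cannot reach the ester. The position of the methyl group is fixed by the constitution of 8, whose α-carbon lies between the carbons that become C5 and C7, so C6 is methylated and C8 carries H without any choice between two phenolic oxygens. No stereocentre remains, since the CH(CH3) carbon of 10 is configurationally labile and becomes sp2 C6; the chief competitor, proton transfer from C1′ of the chain to 9, is met by slow addition of 7 to an excess of 9.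

## Compound list

1 | 1-octacosanol | CCCCCCCCCCCCCCCCCCCCCCCCCCCCO | starting material
2 | 1-iodooctacosane | CCCCCCCCCCCCCCCCCCCCCCCCCCCCI | intermediate
3 | 4-hydroxy-6-methyl-2H-pyran-2-one (triacetic acid lactone) | Cc1cc(O)cc(=O)o1 | starting material
4 | dilithio dianion of 3 (4-oxido, exocyclic CH2 carbanion) | [Li+].[Li+].[CH2-]c1cc([O-])cc(=O)o1 | intermediate
5 | 4-hydroxy-6-nonacosyl-2H-pyran-2-one | CCCCCCCCCCCCCCCCCCCCCCCCCCCCCc1cc(O)cc(=O)o1 | intermediate
6 | 4-hydroxy-2-methoxy-6-nonacosylpyrylium trifluoromethanesulfonate | CCCCCCCCCCCCCCCCCCCCCCCCCCCCCc1cc(O)cc(OC)[o+]1.[O-]S(=O)(=O)C(F)(F)F | intermediate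
7 | 2-methoxy-6-nonacosyl-4H-pyran-4-one | CCCCCCCCCCCCCCCCCCCCCCCCCCCCCc1cc(=O)cc(OC)o1 | intermediate
8 | methyl 2-methyl-3-oxobutanoate | CC(=O)C(C)C(=O)OC | starting material
9 | dilithio dianion of 8 (C2 and C4 deprotonated, drawn as the carbanion form) | [Li+].[Li+].[CH2-]C(=O)[C-](C)C(=O)OC | intermediate
10 | lithium enolate of methyl 2-methyl-3-oxo-4-(6-nonacosyl-4-oxo-4H-pyran-2-yl)butanoate (drawn as the carbanion form) | [Li+].CCCCCCCCCCCCCCCCCCCCCCCCCCCCCc1cc(=O)cc(CC(=O)[C-](C)C(=O)OC)o1 | intermediate
11 | 5,7-dihydroxy-6-methyl-2-nonacosyl-4H-chromen-4-one (achiral) | CCCCCCCCCCCCCCCCCCCCCCCCCCCCCc1cc(=O)c2c(O)c(C)c(O)cc2o1 | target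

## Step count and least certain steps

Total step count: 4. Longest linear sequence: 4 (1 → 2 → 5 → 7 → 11).

**Step 4 (key step, proposed new method).**
- Most likely failure: proton transfer from the vinylogously acidic C1′ methylene of 7 to the strongly basic 9 outruns addition at C2, so both partners are simply returned on work-up.
- The sequence may also halt after the first bond if the side chain stays doubly deprotonated.
- On long heating, alkoxide may open the pyrone ring and so reopen the 6-/8-methyl question.
- Fallback (known chemistry only; the heterocycle is closed last, on a phenol whose symmetry removes the choice of oxygen): it sets out from 2 and comes back at 11. Commercial 2,6-dimethoxytoluene is borylated at its only unhindered C–H by iridium-catalysed C–H borylation with B2pin2 to give 2-(3,5-dimethoxy-4-methylphenyl)-4,4,5,5-tetramethyl-1,3,2-dioxaborolane F1. Oxidation with H2O2 gives 3,5-dimethoxy-4-methylphenol F2, whose two ortho positions are equivalent. Friedel–Crafts/Fries acetylation (Ac2O, BF3·OEt2) gives 1-(6-hydroxy-2,4-dimethoxy-3-methylphenyl)ethan-1-one F3. Claisen condensation with ethyl acetate (NaH) gives 1-(6-hydroxy-2,4-dimethoxy-3-methylphenyl)butane-1,3-dione F4, and acid cyclodehydration gives 5,7-dimethoxy-2,6-dimethyl-4H-chromen-4-one F5. Lateral deprotonation of the 2-methyl group (LDA, THF) and alkylation with 2 gives 5,7-dimethoxy-6-methyl-2-nonacosyl-4H-chromen-4-one F6. BBr3 in CH2Cl2 then cleaves both ethers to give 11. This is longer and uses methyl ethers as protection, but every operation is standard.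

**Step 2.**
- Most likely failure: a slow SN2 reaction, because the waxy iodide leaves solution below room temperature, while on warming the aggregated dianion decays or turns to E2 elimination and O-alkylation.
- Proton exchange between the product anion and 4 could also lead to a second alkylation.
- Fallback (carbonyl addition in place of substitution): it sets out from 1, uses 4 again, and comes back at 5. Oxidation of 1 (TEMPO, PhI(OAc)2, warm CH2Cl2) gives octacosanal F7. Aldol addition of 4, fast even at 0 °C, gives racemic 4-hydroxy-6-(2-hydroxynonacosyl)-2H-pyran-2-one F8. Acid-catalysed dehydration (p-TsOH, toluene, reflux) gives the conjugated 4-hydroxy-6-[(E)-nonacos-1-en-1-yl]-2H-pyran-2-one F9. Hydrogenation of the exocyclic alkene (H2, Pd/C, warm EtOAc–THF) gives 5.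

**Step 3.**
- Most likely failure: methyl transfer to O4 instead of the lactone carbonyl oxygen, if part of 5 is ionised.
- Further risks are a second methylation of the product at C4=O during a slow quench, and hydrolysis of the vinylogous carbonate on work-up.
- Fallback (the methoxypyrone ring is built by cycloaddition, with no ambident methylation): it sets out from 2 and comes back at 7. The lithium dienolate of commercial 2,2,6-trimethyl-4H-1,3-dioxin-4-one (LDA, THF–DMPU) is alkylated at its γ-carbon with 2 to give 2,2-dimethyl-6-nonacosyl-4H-1,3-dioxin-4-one F10. Thermolysis (toluene, 110 °C, sealed tube) releases the acylketene 3-oxodotriacont-1-en-1-one F11. F11 is trapped in a hetero-Diels–Alder reaction by 1,1-dimethoxyethene to give 2,2-dimethoxy-6-nonacosyl-2,3-dihydro-4H-pyran-4-one F12, which loses methanol to give 7.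

## Further compounds

F1 | step 4 | 2-(3,5-dimethoxy-4-methylphenyl)-4,4,5,5-tetramethyl-1,3,2-dioxaborolane | COc1cc(B2OC(C)(C)C(C)(C)O2)cc(OC)c1C
F2 | step 4 | 3,5-dimethoxy-4-methylphenol | COc1cc(O)cc(OC)c1C
F3 | step 4 | 1-(6-hydroxy-2,4-dimethoxy-3-methylphenyl)ethan-1-one | CC(=O)c1c(O)cc(OC)c(C)c1OC
F4 | step 4 | 1-(6-hydroxy-2,4-dimethoxy-3-methylphenyl)butane-1,3-dione | CC(=O)CC(=O)c1c(O)cc(OC)c(C)c1OC
F5 | step 4 | 5,7-dimethoxy-2,6-dimethyl-4H-chromen-4-one | Cc1cc(=O)c2c(OC)c(C)c(OC)cc2o1
F6 | step 4 | 5,7-dimethoxy-6-methyl-2-nonacosyl-4H-chromen-4-one | CCCCCCCCCCCCCCCCCCCCCCCCCCCCCc1cc(=O)c2c(OC)c(C)c(OC)cc2o1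
F7 | step 2 | octacosanal | CCCCCCCCCCCCCCCCCCCCCCCCCCCC=O
F8 | step 2 | 4-hydroxy-6-(2-hydroxynonacosyl)-2H-pyran-2-one (racemic) | CCCCCCCCCCCCCCCCCCCCCCCCCCCC(O)Cc1cc(O)cc(=O)o1
F9 | step 2 | 4-hydroxy-6-[(E)-nonacos-1-en-1-yl]-2H-pyran-2-one | CCCCCCCCCCCCCCCCCCCCCCCCCCC/C=C/c1cc(O)cc(=O)o1
F10 | step 3 | 2,2-dimethyl-6-nonacosyl-4H-1,3-dioxin-4-one | CCCCCCCCCCCCCCCCCCCCCCCCCCCCCC1=CC(=O)OC(C)(C)O1
F11 | step 3 | 3-oxodotriacont-1-en-1-one (acylketene, transient) | CCCCCCCCCCCCCCCCCCCCCCCCCCCCCC(=O)C=C=O
F12 | step 3 | 2,2-dimethoxy-6-nonacosyl-2,3-dihydro-4H-pyran-4-one | CCCCCCCCCCCCCCCCCCCCCCCCCCCCCC1=CC(=O)CC(OC)(OC)O1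
A1 | alternative 1 | 1-(2,4,6-trihydroxy-3-methylphenyl)ethan-1-one | CC(=O)c1c(O)cc(O)c(C)c1O
A2 | alternative 1 | triacontanoyl chloride | CCCCCCCCCCCCCCCCCCCCCCCCCCCCCC(=O)Cl
A3 | alternative 1 | 1-(2,4,6-trihydroxy-3-methylphenyl)dotriacontane-1,3-dione | CCCCCCCCCCCCCCCCCCCCCCCCCCCCCC(=O)CC(=O)c1c(O)cc(O)c(C)c1O
A4 | alternative 1 | 5,7-dihydroxy-8-methyl-2-nonacosyl-4H-chromen-4-one | CCCCCCCCCCCCCCCCCCCCCCCCCCCCCc1cc(=O)c2c(O)cc(O)c(C)c2o1
A5 | alternative 2 | 1,3-dioxoisoindolin-2-yl triacontanoate | CCCCCCCCCCCCCCCCCCCCCCCCCCCCCC(=O)ON1C(=O)c2ccccc2C1=O
A6 | alternative 2 | 5,7-dihydroxy-6-methyl-4H-chromen-4-one | Cc1c(O)cc2occc(=O)c2c1O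
A7 | alternative 2 | 5,7-dihydroxy-6-methyl-2-nonacosylchroman-4-one (racemic) | CCCCCCCCCCCCCCCCCCCCCCCCCCCCCC1CC(=O)c2c(O)c(C)c(O)cc2O1
A8 | alternative 3 | 2,6-dimethyl-4H-pyran-4-one | Cc1cc(=O)cc(C)o1
A9 | alternative 3 | 2-methyl-6-nonacosyl-4H-pyran-4-one | CCCCCCCCCCCCCCCCCCCCCCCCCCCCCc1cc(=O)cc(C)o1
A10 | alternative 3 | 2-methylpropanedioyl dichloride (methylmalonyl dichloride) | CC(C(=O)Cl)C(=O)Cl
A11 | alternative 3 | 5,7-dihydroxy-2,6-dimethyl-8-octacosyl-4H-chromen-4-one | CCCCCCCCCCCCCCCCCCCCCCCCCCCCc1c(O)c(C)c(O)c2c(=O)cc(C)oc12
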